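The six-membered ring is closed across the ring-fusion alkene C3a=C4 (hexahydroindene numbering), which lies next to the quaternary carbons C7a and C7. The cyclopentane is read as a latent 2,2-disubstituted cyclopentane-1,3-dione (C1 and C3a as carbonyls, C7a between them). An achiral enal-dione is desymmetrised by a chiral N-heterocyclic carbene: the enal α-carbon (C4) adds to one of two enantiotopic carbonyls (C3a) and the aldolate is trapped as a β-lactone. This single operation forms the C3a–C4 bond and the carbocycle, fixes C7a, and stores the alkene as a lactone that later leaves as CO2. The remaining C1 ketone then directs a ketene [2+2] that sets C1 and C2.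

Key step: step 5

Numbering used throughout (hexahydro-1H-indene of the target): C1 (quaternary, methyl and side chain), C2 (CO2H), C3, C3a=C4, C5, C6, C7 (gem-dimethyl), C7a (angular methyl).
Assumption: the sense of carbonyl selection by the aminoindanol-derived carbene is not predicted here; the catalyst antipode that delivers the (7aS) series is used (the other antipode would give the enantiomer).

Step 1
Reactants: 1 2-methylcyclopentane-1,3-dione; 2 3-methylbut-2-en-1-ol (prenol)
Product: 3 2-methyl-3-[(3-methylbut-2-en-1-yl)oxy]cyclopent-2-en-1-one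
Conditions: PPh3, DIAD, THF, 0 °C to rt
Reagents that add atoms: none
Why: Mitsunobu O-alkylation of the acidic cyclic 1,3-dione with a primary allylic alcohol should give the vinylogous ester directly and avoid the C-prenylation that base-mediated alkylation gives; no stereocentre is formed.

Step 2
Reactants: 3 2-methyl-3-[(3-methylbut-2-en-1-yl)oxy]cyclopent-2-en-1-one
Product: 4 2-methyl-2-(2-methylbut-3-en-2-yl)cyclopentane-1,3-dione
Conditions: PhMe, BHT (cat.), 180 °C, sealed tube
Reagents that add atoms: none
Why: Thermal Claisen ([3,3]-sigmatropic) rearrangement of the allyl vinylogous ester, driven by C=O formation, joins C7a to C7 as two fully substituted carbons (reverse prenylation); the product is achiral because the two ring carbonyls are equivalent.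

Step 3
Reactants: 4 2-methyl-2-(2-methylbut-3-en-2-yl)cyclopentane-1,3-dione
Product: 5 3-methyl-3-(1-methyl-2,5-dioxocyclopentyl)butanal
Conditions: PdCl2(PhCN)2 (10 mol %), CuCl2·2H2O (10 mol %), AgNO2 (5 mol %), O2 (1 atm), t-BuOH/MeNO2, rt
Reagents that add atoms: dioxygen O=O
Why: Nitrite-modified, aldehyde-selective Wacker oxidation should place oxygen on the terminal carbon because the quaternary allylic carbon blocks Markovnikov attack, while the ketones are inert; no stereocentre is formed.

Step 4
Reactants: 5 3-methyl-3-(1-methyl-2,5-dioxocyclopentyl)butanal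
Product: 6 (2E)-5-methyl-5-(1-methyl-2,5-dioxocyclopentyl)hex-2-enal
Conditions: Ph3P=CHCHO, PhMe, 80 °C
Reagents that add atoms: (triphenylphosphoranylidene)acetaldehyde O=CC=P(c1ccccc1)(c1ccccc1)c1ccccc1
Why: Wittig olefination with the stabilised formyl ylide reacts only at the aldehyde and should give the E-enal needed as the carbene acceptor; the hindered ring ketones do not react.

Step 5
Reactants: 6 (2E)-5-methyl-5-(1-methyl-2,5-dioxocyclopentyl)hex-2-enal
Product: 7 (3aS,4S,7aS)-7,7,7a-trimethyl-1-oxooctahydro-1H-indene-4,3a-carbolactone (cis-fused keto β-lactone; lactone O on C3a, lactone C=O on C4, both on the face of the C7a methyl)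
Conditions: (5aR,10bS)-2-mesityl-5a,10b-dihydro-4H,6H-indeno[2,1-b][1,2,4]triazolo[4,3-d][1,4]oxazin-2-ium chloride (15 mol %), i-Pr2NEt (1 equiv), CH2Cl2, 35 °C
Reagents that add atoms: none
Why: The carbene adds to the aldehyde, the extended Breslow intermediate is protonated at the former β-carbon (C5) by i-Pr2NEt·H+ to give an azolium enolate, whose α-carbon (C4) attacks one ring carbonyl (C3a); the tertiary alkoxide then acylates on the acyl azolium, releasing the catalyst and the β-lactone. The closest known reaction type is the carbene-catalysed desymmetrising intramolecular aldol–lactonisation of enal-tethered 2,2-disubstituted cycloalkane-1,3-diones, established for five-membered carbocycles and here lengthened by one carbon, with the gem-dimethyl group aiding closure. The carbocycle closes by a 6-(enolexo)-exo-trig aldol and the lactone by a 4-exo-trig acyl transfer. C7a is set by the chiral catalyst through its choice between the two enantiotopic carbonyls; C3a and C4 follow from the tether, which can reach the carbonyl only from its own side (cis ring fusion, oxygen syn to the C7a methyl), and from the cis geometry of the four-membered ring, and both are erased when CO2 leaves in step 8. The step needs enolate chemistry to win over direct homoenolate addition to the ketone, which would close a five-membered ring; the weak amine base and its conjugate acid favour β-protonation, and the hindered, unactivated ketone is a poor homoenolate acceptor.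

Step 6
Reactants: 7 keto β-lactone
Product: 8 C1 enol triflate of 7 (C1=C2 alkene, OSO2CF3 on C1; β-lactone and the three stereocentres unchanged)
Conditions: KN(SiMe3)2, THF, −78 °C; then PhNTf2, −78 to 0 °C
Reagents that add atoms: N-phenylbis(trifluoromethanesulfonimide) O=S(=O)(N(c1ccccc1)S(=O)(=O)C(F)(F)F)C(F)(F)F
Why: Kinetic enolisation at C2, the only enolisable position of the ketone, followed by O-triflation gives the alkenyl triflate; at −78 °C the hindered amide base should deprotonate the ketone much faster than it attacks or enolises the β-lactone, and no stereocentre is touched.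

Step 7
Reactants: 8 enol triflate; 9 tert-butyl(3-iodopropoxy)dimethylsilane
Product: 11 C1-[3-(tert-butyldimethylsilyloxy)propyl] alkene (OSO2CF3 of 8 replaced by CH2CH2CH2OTBS; β-lactone intact), via alkylzinc iodide 10 (not isolated)
Conditions: 9, Zn dust, LiCl, THF, 40 °C; then 8, PdCl2(dppf) (5 mol %), THF/NMP, 50 °C
Reagents that add atoms: none
Why: Negishi sp2–sp3 cross-coupling under neutral conditions installs the three-carbon side-chain stub on C1; alkenyl triflates flanked by a quaternary carbon are good partners, and the β-lactone and silyl ether should tolerate the organozinc.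

Step 8
Reactants: 11 C1-alkylated alkene with β-lactone
Product: 13 2,2-dichlorocyclobutanone cis-fused across C1–C2 of the 7,7,7a-trimethyl-hexahydroindene (CCl2 on C1, C=O on C2, both syn to the C7a methyl; C3a=C4 alkene; side chain CH2CH2CH2OTBS on C1), via lactone-bearing dichlorocyclobutanone 12 (not isolated)
Conditions: Cl3CCOCl, Zn(Cu), DME/Et2O, rt; filter; then PhMe, 130 °C, sealed tube
Reagents that add atoms: trichloroacetyl chloride ClC(Cl)(Cl)C(Cl)=O
Why: Dichloroketene [2+2] cycloaddition to the only alkene, with the usual regiochemistry (carbonyl carbon to the less substituted C2, CCl2 to C1) and approach from the convex face that carries the angular methyl (the other face is blocked by the folded six-membered ring and its axial C7 methyl), should set C1 and C2 cis to each other and to the C7a methyl; heating then extrudes CO2 from the β-lactone by stereospecific [2+2] cycloreversion and unveils the C3a=C4 alkene.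

Step 9
Reactants: 13 alkene dichlorocyclobutanone
Product: 14 2-(trimethylsilyl)ethyl (1S,2S,7aS)-1-{3-[(tert-butyldimethylsilyl)oxy]propyl}-1-(dichloromethyl)-7,7,7a-trimethyl-2,3,5,6,7,7a-hexahydro-1H-indene-2-carboxylate
Conditions: Me3SiCH2CH2OH (3 equiv), NaH (0.2 equiv), THF, 0 °C
Reagents that add atoms: 2-(trimethylsilyl)ethanol C[Si](C)(C)CCO
Why: Haloform-type cleavage of the α,α-dichlorocyclobutanone: the alkoxide adds to the strained carbonyl and the dichloromethyl carbanion leaves, so C2 keeps the carboxyl carbon and C1 the one-carbon unit with both configurations retained; the base is catalytic and cold to avoid epimerisation at C2.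

Step 10
Reactants: 14 dichloromethyl ester
Product: 15 2-(trimethylsilyl)ethyl (1R,2S,7aS)-1-{3-[(tert-butyldimethylsilyl)oxy]propyl}-1,7,7,7a-tetramethyl-2,3,5,6,7,7a-hexahydro-1H-indene-2-carboxylate
Conditions: Bu3SnH (4 equiv), AIBN (portions), PhMe, 110 °C
Reagents that add atoms: none
Why: Radical-chain hydrodechlorination with the tin hydride reduces CHCl2 to the C1 methyl group without touching a stereocentre; the ester, silyl ether and trisubstituted alkene are inert to stannyl radicals.

Step 11
Reactants: 15 silyl ether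
Product: 16 2-(trimethylsilyl)ethyl (1R,2S,7aS)-1-(3-hydroxypropyl)-1,7,7,7a-tetramethyl-2,3,5,6,7,7a-hexahydro-1H-indene-2-carboxylate
Conditions: camphorsulfonic acid (10 mol %), MeOH/CH2Cl2, 0 °C
Reagents that add atoms: none
Why: Acid-catalysed methanolysis removes the primary TBS ether selectively; the 2-(trimethylsilyl)ethyl ester needs fluoride and survives.

Step 12
Reactants: 16 primary alcohol
Product: 17 2-(trimethylsilyl)ethyl (1R,2S,7aS)-1,7,7,7a-tetramethyl-1-(3-oxopropyl)-2,3,5,6,7,7a-hexahydro-1H-indene-2-carboxylate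
Conditions: Dess–Martin periodinane, NaHCO3, CH2Cl2, rt
Reagents that add atoms: none
Why: Dess–Martin oxidation of the primary alcohol to the aldehyde under buffered, neutral conditions; no epimerisable centre is affected.

Step 13
Reactants: 17 aldehyde
Product: 18 2-(trimethylsilyl)ethyl (1R,2S,7aS)-1-[(3Z)-5-methoxy-4-methyl-5-oxopent-3-en-1-yl]-1,7,7,7a-tetramethyl-2,3,5,6,7,7a-hexahydro-1H-indene-2-carboxylate
Conditions: (CF3CH2O)2P(O)CH(CH3)CO2CH3, KN(SiMe3)2, 18-crown-6, THF, −78 °C
Reagents that add atoms: methyl 2-[bis(2,2,2-trifluoroethoxy)phosphoryl]propanoate COC(=O)C(C)P(=O)(OCC(F)(F)F)OCC(F)(F)F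
Why: Still–Gennari olefination with the bis(trifluoroethyl) phosphonopropionate should give the Z-trisubstituted enoate (ester cis to the chain) under kinetic control, which sets the side-chain alkene geometry.

Step 14
Reactants: 18 diester
Product: 19 (1R,2S,7aS)-1-[(3Z)-5-methoxy-4-methyl-5-oxopent-3-en-1-yl]-1,7,7,7a-tetramethyl-2,3,5,6,7,7a-hexahydro-1H-indene-2-carboxylic acid
Conditions: Bu4NF, THF, rt; aq. NH4Cl work-up
Reagents that add atoms: none
Why: Fluoride-induced β-elimination cleaves the 2-(trimethylsilyl)ethyl ester under conditions that should neither epimerise C2 nor touch the methyl enoate.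

Step 15
Reactants: 19 enoate acid
Product: 20 (1R,2S,7aS)-1-[(3Z)-5-hydroxy-4-methylpent-3-en-1-yl]-1,7,7,7a-tetramethyl-2,3,5,6,7,7a-hexahydro-1H-indene-2-carboxylic acid
Conditions: i-Bu2AlH (3.5 equiv), CH2Cl2, −78 °C; aq. Rochelle salt, then pH 3
Reagents that add atoms: none
Why: The acid is first deprotonated to an aluminium carboxylate that resists hydride at −78 °C, so i-Bu2AlH should reduce only the enoate to the Z-allylic alcohol (1,2-reduction, geometry retained).

Step 16
Reactants: 20 hydroxy acid
Product: 21 (1R,2S,7aS)-1-[(3Z)-5-acetoxy-4-methylpent-3-en-1-yl]-1,7,7,7a-tetramethyl-2,3,5,6,7,7a-hexahydro-1H-indene-2-carboxylic acid (target)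
Conditions: Ac2O, pyridine, DMAP (cat.), CH2Cl2, 0 °C to rt; aq. NaHCO3, then acidify
Reagents that add atoms: acetic anhydride CC(=O)OC(C)=O
Why: Acetylation of the primary allylic alcohol; any mixed anhydride formed at the hindered acid is hydrolysed during the bicarbonate work-up, which should leave the target.

Compound list
1 | 2-methylcyclopentane-1,3-dione | CC1C(=O)CCC1=O | starting material
2 | 3-methylbut-2-en-1-ol (prenol) | CC(C)=CCO | starting material
3 | 2-methyl-3-[(3-methylbut-2-en-1-yl)oxy]cyclopent-2-en-1-one | CC1=C(OCC=C(C)C)CCC1=O | intermediate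
4 | 2-methyl-2-(2-methylbut-3-en-2-yl)cyclopentane-1,3-dione | CC1(C(C)(C)C=C)C(=O)CCC1=O | intermediate
5 | 3-methyl-3-(1-methyl-2,5-dioxocyclopentyl)butanal | CC1(C(C)(C)CC=O)C(=O)CCC1=O | intermediate
6 | (2E)-5-methyl-5-(1-methyl-2,5-dioxocyclopentyl)hex-2-enal | O=C/C=C/CC(C)(C)C1(C)C(=O)CCC1=O | intermediate
7 | (3aS,4S,7aS)-7,7,7a-trimethyl-1-oxooctahydro-1H-indene-4,3a-carbolactone | O=C1O[C@]23CCC(=O)[C@@]2(C)C(C)(C)CC[C@H]13 | intermediate
8 | C1 enol triflate of 7 | O=C1O[C@]23CC=C(OS(=O)(=O)C(F)(F)F)[C@@]2(C)C(C)(C)CC[C@H]13 | intermediate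
9 | tert-butyl(3-iodopropoxy)dimethylsilane | CC(C)(C)[Si](C)(C)OCCCI | starting material
10 | [3-(tert-butyldimethylsilyloxy)propyl]zinc iodide | CC(C)(C)[Si](C)(C)OCCC[Zn]I | intermediate (not isolated)
11 | C1-[3-(tert-butyldimethylsilyloxy)propyl] alkene with β-lactone | O=C1O[C@]23CC=C(CCCO[Si](C)(C)C(C)(C)C)[C@@]2(C)C(C)(C)CC[C@H]13 | intermediate
12 | dichlorocyclobutanone across C1–C2 with β-lactone still in place | O=C1O[C@]23C[C@@H]4C(=O)C(Cl)(Cl)[C@]4(CCCO[Si](C)(C)C(C)(C)C)[C@@]2(C)C(C)(C)CC[C@H]13 | intermediate (not isolated)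
13 | dichlorocyclobutanone across C1–C2 with C3a=C4 alkene | CC(C)(C)[Si](C)(C)OCCC[C@]13C(Cl)(Cl)C(=O)[C@H]1CC2=CCCC(C)(C)[C@@]23C | intermediate
14 | 2-(trimethylsilyl)ethyl (1S,2S,7aS)-1-{3-[(tert-butyldimethylsilyl)oxy]propyl}-1-(dichloromethyl)-7,7,7a-trimethyl-2,3,5,6,7,7a-hexahydro-1H-indene-2-carboxylate | CC(C)(C)[Si](C)(C)OCCC[C@]1(C(Cl)Cl)[C@@H](C(=O)OCC[Si](C)(C)C)CC2=CCCC(C)(C)[C@@]21C | intermediate
15 | 2-(trimethylsilyl)ethyl (1R,2S,7aS)-1-{3-[(tert-butyldimethylsilyl)oxy]propyl}-1,7,7,7a-tetramethyl-2,3,5,6,7,7a-hexahydro-1H-indene-2-carboxylate | CC(C)(C)[Si](C)(C)OCCC[C@]1(C)[C@@H](C(=O)OCC[Si](C)(C)C)CC2=CCCC(C)(C)[C@@]21C | intermediate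
16 | 2-(trimethylsilyl)ethyl (1R,2S,7aS)-1-(3-hydroxypropyl)-1,7,7,7a-tetramethyl-2,3,5,6,7,7a-hexahydro-1H-indene-2-carboxylate | OCCC[C@]1(C)[C@@H](C(=O)OCC[Si](C)(C)C)CC2=CCCC(C)(C)[C@@]21C | intermediate
17 | 2-(trimethylsilyl)ethyl (1R,2S,7aS)-1,7,7,7a-tetramethyl-1-(3-oxopropyl)-2,3,5,6,7,7a-hexahydro-1H-indene-2-carboxylate | O=CCC[C@]1(C)[C@@H](C(=O)OCC[Si](C)(C)C)CC2=CCCC(C)(C)[C@@]21C | intermediate
18 | 2-(trimethylsilyl)ethyl (1R,2S,7aS)-1-[(3Z)-5-methoxy-4-methyl-5-oxopent-3-en-1-yl]-1,7,7,7a-tetramethyl-2,3,5,6,7,7a-hexahydro-1H-indene-2-carboxylate | COC(=O)/C(C)=C\CC[C@]1(C)[C@@H](C(=O)OCC[Si](C)(C)C)CC2=CCCC(C)(C)[C@@]21C | intermediate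
19 | (1R,2S,7aS)-1-[(3Z)-5-methoxy-4-methyl-5-oxopent-3-en-1-yl]-1,7,7,7a-tetramethyl-2,3,5,6,7,7a-hexahydro-1H-indene-2-carboxylic acid | COC(=O)/C(C)=C\CC[C@]1(C)[C@@H](C(=O)O)CC2=CCCC(C)(C)[C@@]21C | intermediate
20 | (1R,2S,7aS)-1-[(3Z)-5-hydroxy-4-methylpent-3-en-1-yl]-1,7,7,7a-tetramethyl-2,3,5,6,7,7a-hexahydro-1H-indene-2-carboxylic acid | OC/C(C)=C\CC[C@]1(C)[C@@H](C(=O)O)CC2=CCCC(C)(C)[C@@]21C | intermediate
21 | (1R,2S,7aS)-1-[(3Z)-5-acetoxy-4-methylpent-3-en-1-yl]-1,7,7,7a-tetramethyl-2,3,5,6,7,7a-hexahydro-1H-indene-2-carboxylic acid | CC(=O)OC/C(C)=C\CC[C@]1(C)[C@@H](C(=O)O)CC2=CCCC(C)(C)[C@@]21C | target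

Total step count: 16. Longest linear sequence: 16 steps (from 1; compound 9 is commercial and enters at step 7).

Steps most likely to fail

1. Step 5. The catalyst-bound intermediate may partition toward direct homoenolate addition to the ketone (five-membered closure), or the two carbonyls may be discriminated poorly. The fallback sets out from 5 and comes back at 7. Horner–Wadsworth–Emmons reaction of 5 with tert-butyl diethylphosphonoacetate (NaH, THF) would give tert-butyl (2E)-5-methyl-5-(1-methyl-2,5-dioxocyclopentyl)hex-2-enoate F1. Hydrogenation (H2, Pd/C, EtOAc) would give tert-butyl 5-methyl-5-(1-methyl-2,5-dioxocyclopentyl)hexanoate F2, and CF3CO2H would free 5-methyl-5-(1-methyl-2,5-dioxocyclopentyl)hexanoic acid F3. Activation of F3 with TsCl, i-Pr2NEt and LiCl in the presence of the chiral isothiourea (S)-homobenzotetramisole gives an ammonium enolate that can react only through its α-carbon. This nucleophile-catalysed aldol–lactonisation, a known desymmetrisation of dione acids, should close to 7.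

2. Step 8. The β-lactone may be lost before or during the cycloaddition (ionisation of its tertiary C–O bond by zinc chloride, or base-induced opening already in step 6), or the cycloaddition at the congested alkene may stall. The fallback sets out from 7 and comes back at 13. CO2 is extruded first (PhMe, 130 °C) to give (7aS)-7,7,7a-trimethyl-2,3,5,6,7,7a-hexahydro-1H-inden-1-one F4. Triflation (KN(SiMe3)2, PhNTf2) would give (7aS)-7,7,7a-trimethyl-5,6,7,7a-tetrahydro-3H-inden-1-yl trifluoromethanesulfonate F5, and Negishi coupling with 10 would give tert-butyldimethyl[3-(7,7,7a-trimethyl-5,6,7,7a-tetrahydro-3H-inden-1-yl)propoxy]silane F6 (quaternary centre as in F4). Dichloroketene is then added in deficiency, relying on the higher reactivity of the cyclopentene double bond over the ring-fusion cyclohexene double bond, to reach 13.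

3. Step 3. Oxidation of the doubly neopentyl vinyl group may be slow, or oxygen may be delivered to the internal carbon. The fallback sets out from 4 and comes back at 5. RhCl(PPh3)3-catalysed hydroboration with catecholborane, which is chemoselective for the alkene over the ketones, followed by oxidation with NaBO3·4H2O would give 2-(4-hydroxy-2-methylbutan-2-yl)-2-methylcyclopentane-1,3-dione F7. Dess–Martin oxidation of F7 would give 5.

Further compounds
F1 | step 5 | tert-butyl (2E)-5-methyl-5-(1-methyl-2,5-dioxocyclopentyl)hex-2-enoate | CC(C)(C)OC(=O)/C=C/CC(C)(C)C1(C)C(=O)CCC1=O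
F2 | step 5 | tert-butyl 5-methyl-5-(1-methyl-2,5-dioxocyclopentyl)hexanoate | CC(C)(C)OC(=O)CCCC(C)(C)C1(C)C(=O)CCC1=O
F3 | step 5 | 5-methyl-5-(1-methyl-2,5-dioxocyclopentyl)hexanoic acid | OC(=O)CCCC(C)(C)C1(C)C(=O)CCC1=O
F4 | step 8 | (7aS)-7,7,7a-trimethyl-2,3,5,6,7,7a-hexahydro-1H-inden-1-one | O=C1CCC2=CCCC(C)(C)[C@@]21C
F5 | step 8 | (7aS)-7,7,7a-trimethyl-5,6,7,7a-tetrahydro-3H-inden-1-yl trifluoromethanesulfonate | O=S(=O)(OC1=CCC2=CCCC(C)(C)[C@@]21C)C(F)(F)F
F6 | step 8 | tert-butyldimethyl[3-(7,7,7a-trimethyl-5,6,7,7a-tetrahydro-3H-inden-1-yl)propoxy]silane, quaternary centre as in F4 | CC(C)(C)[Si](C)(C)OCCCC1=CCC2=CCCC(C)(C)[C@@]21C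
F7 | step 3 | 2-(4-hydroxy-2-methylbutan-2-yl)-2-methylcyclopentane-1,3-dione | CC1(C(C)(C)CCO)C(=O)CCC1=O
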